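The earlier runs and the new flask are calculated with constants of no real substance; noise was put on by code.

In the closed, stirred vessel gas dissolves as reagent, and free catalyst takes up that reagent and passes through intermediates A, B and C. C then releases target and free catalyst, while two B can pair off into spent catalyst.

common to all: gas 32 mM (held)

|  | substrate | free catalyst | remark | time |
|---|---|---|---|---|
| birch | 0.050 M | 5 mol% | run made earlier |  |
| maple | 0.075 M | 5 mol% | run made earlier |  |
| alder | 0.10 M | 2.5 mol% | run made earlier |  |
| flask | 0.10 M | 5 mol% |  | 4.0 min |

- birch (time / min: target / %, substrate / %): 0.417: 12, 85; 1.00: 26, 75; 2.00: 41, 56; 3.00: 54, 47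
- maple (time / min: target / %, substrate / %): 0.833: 28, 70; 1.50: 41, 59; 2.50: 56, 42; 3.00: 59, 37
- alder (time / min: target / %, substrate / %): 0.250: 7, 93; 0.667: 19, 83; 1.33: 28, 71; 3.00: 49, 53

(each reading ± 1.5 percentage points)

- at the start none of reagent is dissolved
- reactions considered so far: substrate + catalyst intermediate B -> catalyst intermediate C; 2 catalyst intermediate B -> spent catalyst; catalyst intermediate C -> free catalyst + target; catalyst intermediate A -> released group + catalyst intermediate B; gas <-> reagent; reagent + free catalyst -> catalyst intermediate A

1. the target standing at 4.0 min, as a percentage of the substrate charged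
2. the change that raises the amount of target at 4.0 min, in percent of the substrate charged most ("none" if none brings more than 2 percentage points) (Sunday's / Saturday's / Friday's / none)
3. amount of target at 4.0 min, in percent of the substrate charged, after Sunday's

- Sunday's: doubling the transfer coefficient of the gas, all else as stated
- Saturday's: doubling the amount of free catalyst, all else as stated
- Friday's: doubling the saturation concentration of gas, all else as stated

For this flask 20.0 mM·min is the catalyst dose D, charged catalyst concentration times elapsed time. In maple and alder, the percentage of substrate left appears to follow D, as a pseudo-first-order decay would. Maple at 0.833 min (D = 3.12 mM·min) reads 70%, and alder at 1.33 min (D = 3.33 mM·min) reads 71%. Maple also gives the effect of doubling D, from 5.62 mM·min to 11.2 mM·min: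

f = 37% / 59% = 0.627 per doubling

Time comes first. By my own reckoning, the flask lies 0.830 doublings past maple's last reading:

substrate left ≈ 37% × f^n = 25.1%, so target ≈ 74.9%

Catalyst comes next. Saturday's takes D to 40.0 mM·min, one more factor f, for a reckoned gain of 9.4 percentage points.

Gas comes last. Neither Sunday's nor Friday's enters D. Alder carries twice birch's substrate, yet at equal D it reads 53% against 47%. Every run held the gas at 32 mM, so my estimate of little gain from either change is an inference.

The forecast gives 75%, Saturday's and 77%: “Doubling the catalyst gives about 88–90%, so Saturday's is best.”

The flask gives 75.0%, the best change is Saturday's, and Sunday's leaves 75.0%.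

substrate + catalyst intermediate B → catalyst intermediate C (k = 3.30 L mol⁻¹ s⁻¹); 2 catalyst intermediate B → spent catalyst (k = 2.30 L mol⁻¹ s⁻¹); catalyst intermediate C → free catalyst + target (k = 0.410 s⁻¹); catalyst intermediate A → released group + catalyst intermediate B (k = 7.40 s⁻¹); gas ⇌ reagent, rate k5*(csat - [reagent]) (kL = 0.0510 s⁻¹); reagent + free catalyst → catalyst intermediate A (k = 1500 L mol⁻¹ s⁻¹) At 4.00 min, 73.8% of the charged catalyst stands spent. This flask read at 8.00 min has Saturday's dose of 40.0 mM·min and holds 86.5% target, while Saturday's adds 12 points to 75.0%. Left until 10 min, the flask reaches D = 50.0 mM·min; f applied to its 24.7% substrate gives 13.4%, and it stands at 11.0%.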